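**Assumption:** the target has no stereocentre and no configurationally stable axis, so it is one achiral compound and no stereocontrol is needed.

## Retrosynthetic overview

1. Target 12 ⇐ 11 (removal of two MOM ethers on ring A) ⇐ 10 (O-methylation of the one free, chelated 2-OH on ring B).
2. Key disconnection: the ring A aryl–C(=O) bond of the depside. Aryl iodide 4 (aryl cation synthon) is joined to an aryloxycarbonyl anion synthon (an acyl anion; reagent equivalent CO plus the 4-OH of 9) by palladium-catalysed aryloxycarbonylation. Both carbons are electrophiles in conventional terms, and the hindered ester C–O bond forms in the same operation.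
3. Ring A fragment 4 ⇐ 2,5-dimethylresorcinol 1 by chlorination, iodination and MOM protection.
4. Ring B fragment 9 ⇐ methyl 2,4-dihydroxy-3,6-dimethylbenzoate 5 by formylation at the free ring position and hydrogenolysis to the third methyl group.
5. No ring is formed: both benzene rings come intact from 1 and 5.

## Route

Step 1
Reactants: 1 2,5-dimethylbenzene-1,3-diol
Product: 2 4-chloro-2,5-dimethylbenzene-1,3-diol
Conditions: SO2Cl2 (1.0 equiv), Et2O, 0 °C
Reagents that add atoms: sulfuryl chloride, O=S(=O)(Cl)Cl
Why: electrophilic aromatic chlorination at one of the two equivalent positions ortho/para to the hydroxyls, where the first chlorine deactivates the ring enough for one equivalent to stop mainly at the monochloride.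

Step 2
Reactants: 2 4-chloro-2,5-dimethylbenzene-1,3-diol
Product: 3 4-chloro-6-iodo-2,5-dimethylbenzene-1,3-diol
Conditions: NIS (1.05 equiv), MeCN, 0 °C to rt, dark
Reagents that add atoms: N-iodosuccinimide, O=C1CCC(=O)N1I
Why: electrophilic aromatic iodination at the only remaining ring C–H, which is ortho to one hydroxyl and para to the other.

Step 3
Reactants: 3 4-chloro-6-iodo-2,5-dimethylbenzene-1,3-diol
Product: 4 1-chloro-3-iodo-4,6-bis(methoxymethoxy)-2,5-dimethylbenzene
Conditions: NaH (2.5 equiv), MOMCl (2.5 equiv), DMF, 0 °C to rt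
Reagents that add atoms: chloromethyl methyl ether, COCCl
Why: Williamson-type O-alkylation of both phenoxides with a small, highly reactive alkylating agent, which caps the phenols that would otherwise compete as nucleophiles in step 6.

Step 4
Reactants: 5 methyl 2,4-dihydroxy-3,6-dimethylbenzoate
Product: 7 methyl 5-formyl-2,4-dihydroxy-3,6-dimethylbenzoate, via alpha-chloro ether 6 (not isolated)
Conditions: Cl2CHOMe (1.5 equiv), TiCl4 (3 equiv), CH2Cl2, −10 °C to rt; then aq. HCl
Reagents that add atoms: dichloromethyl methyl ether, COC(Cl)Cl; water, O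
Why: Rieche formylation, a Friedel–Crafts reaction at the single free ring position (ortho to the 4-OH, para to the 2-OH), with hydrolysis of the chloro ether on work-up.

Step 5
Reactants: 7 methyl 5-formyl-2,4-dihydroxy-3,6-dimethylbenzoate
Product: 9 methyl 2,4-dihydroxy-3,5,6-trimethylbenzoate, via benzylic alcohol 8 (not isolated)
Conditions: H2 (3 bar), 10% Pd/C, AcOH, cat. HCl, rt
Reagents that add atoms: none
Why: catalytic hydrogenation of the aldehyde followed by hydrogenolysis of the electron-rich ortho/para-hydroxybenzylic alcohol gives the methyl group, and the ring carries no halogen to lose.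

Step 6
Reactants: 4 1-chloro-3-iodo-4,6-bis(methoxymethoxy)-2,5-dimethylbenzene; 9 methyl 2,4-dihydroxy-3,5,6-trimethylbenzoate (1.2 equiv)
Product: 10 methyl 4-{[3-chloro-4,6-bis(methoxymethoxy)-2,5-dimethylbenzoyl]oxy}-2-hydroxy-3,5,6-trimethylbenzoate
Conditions: Pd(OAc)2 (5 mol %), Xantphos (10 mol %), CO (5 bar), K2CO3 (1.5 equiv), 4 Å MS, 1,4-dioxane, 100 °C
Reagents that add atoms: carbon monoxide, [C-]#[O+]
Why: Heck-type palladium-catalysed aryloxycarbonylation, in which the C–I bond adds to zerovalent palladium, CO inserts, and 9 is captured at its more acidic, non-chelated 4-OH (the 2-OH stays hydrogen-bonded to the ester) by C–O reductive elimination from the wide-bite-angle Xantphos complex, a step that crowding accelerates; CO plus phenoxide thus act as an aryloxycarbonyl anion joined to the electrophilic iodide carbon, and the shielded aryl chloride is untouched.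

Step 7
Reactants: 10 methyl 4-{[3-chloro-4,6-bis(methoxymethoxy)-2,5-dimethylbenzoyl]oxy}-2-hydroxy-3,5,6-trimethylbenzoate
Product: 11 methyl 4-{[3-chloro-4,6-bis(methoxymethoxy)-2,5-dimethylbenzoyl]oxy}-2-methoxy-3,5,6-trimethylbenzoate
Conditions: MeI (3 equiv), K2CO3 (2 equiv), DMF, 45 °C
Reagents that add atoms: iodomethane, CI
Why: Williamson O-methylation of the only free phenol, where the tetra-ortho-substituted depside ester is too shielded for acyl transfer and the MOM ethers are base-stable.

Step 8
Reactants: 11 methyl 4-{[3-chloro-4,6-bis(methoxymethoxy)-2,5-dimethylbenzoyl]oxy}-2-methoxy-3,5,6-trimethylbenzoate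
Product: 12 methyl 4-[(3-chloro-4,6-dihydroxy-2,5-dimethylbenzoyl)oxy]-2-methoxy-3,5,6-trimethylbenzoate
Conditions: conc. HCl (cat.), MeOH–THF, 45 °C
Reagents that add atoms: none
Why: acid-catalysed acetal exchange releases both phenols as dimethoxymethane; methanol cannot alter the methyl ester, the hindered depside ester resists methanolysis, and neither ring has a free position for electrophilic side reactions.

## Compound list

1 | 2,5-dimethylbenzene-1,3-diol (2,5-dimethylresorcinol) | Cc1cc(O)c(C)c(O)c1 | starting material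
2 | 4-chloro-2,5-dimethylbenzene-1,3-diol | Cc1cc(O)c(C)c(O)c1Cl | intermediate
3 | 4-chloro-6-iodo-2,5-dimethylbenzene-1,3-diol | Cc1c(Cl)c(O)c(C)c(O)c1I | intermediate
4 | 1-chloro-3-iodo-4,6-bis(methoxymethoxy)-2,5-dimethylbenzene | Cc1c(Cl)c(OCOC)c(C)c(OCOC)c1I | intermediate
5 | methyl 2,4-dihydroxy-3,6-dimethylbenzoate | COC(=O)c1c(C)cc(O)c(C)c1O | starting material
6 | methyl 5-[chloro(methoxy)methyl]-2,4-dihydroxy-3,6-dimethylbenzoate (racemic, not isolated) | COC(=O)c1c(C)c(C(Cl)OC)c(O)c(C)c1O | intermediate
7 | methyl 5-formyl-2,4-dihydroxy-3,6-dimethylbenzoate | COC(=O)c1c(C)c(C=O)c(O)c(C)c1O | intermediate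
8 | methyl 2,4-dihydroxy-5-(hydroxymethyl)-3,6-dimethylbenzoate (not isolated) | COC(=O)c1c(C)c(CO)c(O)c(C)c1O | intermediate
9 | methyl 2,4-dihydroxy-3,5,6-trimethylbenzoate | COC(=O)c1c(C)c(C)c(O)c(C)c1O | intermediate
10 | methyl 4-{[3-chloro-4,6-bis(methoxymethoxy)-2,5-dimethylbenzoyl]oxy}-2-hydroxy-3,5,6-trimethylbenzoate | COC(=O)c1c(C)c(C)c(OC(=O)c2c(C)c(Cl)c(OCOC)c(C)c2OCOC)c(C)c1O | intermediate
11 | methyl 4-{[3-chloro-4,6-bis(methoxymethoxy)-2,5-dimethylbenzoyl]oxy}-2-methoxy-3,5,6-trimethylbenzoate | COC(=O)c1c(C)c(C)c(OC(=O)c2c(C)c(Cl)c(OCOC)c(C)c2OCOC)c(C)c1OC | intermediate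
12 | methyl 4-[(3-chloro-4,6-dihydroxy-2,5-dimethylbenzoyl)oxy]-2-methoxy-3,5,6-trimethylbenzoate | COC(=O)c1c(C)c(C)c(OC(=O)c2c(C)c(Cl)c(O)c(C)c2O)c(C)c1OC | target

## Step count and risks

Total step count: 8 (three to fragment 4, two to fragment 9, three after convergence).
Longest linear sequence: 6 steps (1 → 2 → 3 → 4 → 10 → 11 → 12, steps 1, 2, 3, 6, 7, 8).

Steps most likely to fail:

**Step 6 (most risky).** Both partners are di-ortho-substituted, so capture of the carbonylated aryl unit by the hindered phenol may be slow and lose out to reduction or to hydrolysis to the acid. The fallback separates C–C from C–O bond formation. It sets out from 4 and comes back at 10. Hydroxycarbonylation of 4 (Pd(OAc)2, Xantphos, CO 5 bar, K2CO3, H2O–dioxane, 90 °C, then acidification) gives 3-chloro-4,6-bis(methoxymethoxy)-2,5-dimethylbenzoic acid F1. Under neutral, MOM-compatible conditions (1-chloro-N,N,2-trimethylprop-1-en-1-amine, CH2Cl2, rt) this is converted into 3-chloro-4,6-bis(methoxymethoxy)-2,5-dimethylbenzoyl chloride F2. F2 acylates 9 at its 4-OH (NaH 1.0 equiv, THF, 0 °C to rt) to give 10; the 2,6-disubstituted, electron-rich aroyl chloride reacts through an acylium-like pathway that tolerates the hindered phenol.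

**Step 1.** Monochlorination of the symmetric resorcinol can give dichloride and leave starting material. The fallback uses an ester as a blocking group. It sets out from 5 and comes back at 2. Chlorination of 5 (SO2Cl2, Et2O, 0 °C) can only occur at the single free position and gives methyl 5-chloro-2,4-dihydroxy-3,6-dimethylbenzoate F3. Saponification (KOH, H2O, reflux under N2) gives 5-chloro-2,4-dihydroxy-3,6-dimethylbenzoic acid F4, which is not isolated and loses CO2 on acidification and heating, as 2,4-dihydroxybenzoic acids do, to give 2.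

**Step 7.** The chelated 2-OH flanked by the ester and a methyl group may need forcing conditions, under which the depside ester could be cleaved. The fallback installs the methyl ether before the coupling. It sets out from 9 and comes back at 11. Selective benzylation of the non-chelated 4-OH of 9 (BnBr, K2CO3, acetone, rt) gives methyl 4-(benzyloxy)-2-hydroxy-3,5,6-trimethylbenzoate F5. Methylation (MeI, K2CO3, DMF, 50 °C) gives methyl 4-(benzyloxy)-2-methoxy-3,5,6-trimethylbenzoate F6. Hydrogenolysis (H2, Pd/C, EtOAc, rt) gives methyl 4-hydroxy-2-methoxy-3,5,6-trimethylbenzoate F7. F7 is coupled with 4 and CO under the step 6 conditions to give 11 directly.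

## Further compounds

F1 | step 6 | 3-chloro-4,6-bis(methoxymethoxy)-2,5-dimethylbenzoic acid | Cc1c(Cl)c(OCOC)c(C)c(OCOC)c1C(=O)O
F2 | step 6 | 3-chloro-4,6-bis(methoxymethoxy)-2,5-dimethylbenzoyl chloride | Cc1c(Cl)c(OCOC)c(C)c(OCOC)c1C(Cl)=O
F3 | step 1 | methyl 5-chloro-2,4-dihydroxy-3,6-dimethylbenzoate | COC(=O)c1c(C)c(Cl)c(O)c(C)c1O
F4 | step 1 | 5-chloro-2,4-dihydroxy-3,6-dimethylbenzoic acid | OC(=O)c1c(C)c(Cl)c(O)c(C)c1O
F5 | step 7 | methyl 4-(benzyloxy)-2-hydroxy-3,5,6-trimethylbenzoate | COC(=O)c1c(C)c(C)c(OCc2ccccc2)c(C)c1O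
F6 | step 7 | methyl 4-(benzyloxy)-2-methoxy-3,5,6-trimethylbenzoate | COC(=O)c1c(C)c(C)c(OCc2ccccc2)c(C)c1OC
F7 | step 7 | methyl 4-hydroxy-2-methoxy-3,5,6-trimethylbenzoate | COC(=O)c1c(C)c(C)c(O)c(C)c1OC
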